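**Plan**

Decalin numbering: C1 (quaternary; methyl and arylmethyl), C2 (CHMe), C3, C4, C4a (angular methyl), C5 (acid arm), C6 (=CMe2), C7, C8, C8a (H). Ring A = C5–C8 with C4a and C8a; ring B = C1–C4 with C4a and C8a. Ar = 2,5-dimethoxy-3-methylphenyl. Target configuration in this numbering: 1S,2S,4aR,5S,8aR.

- Cuts, backwards: quinone from its hydroquinone dimethyl ether; the acid arm at C5–CH2 and CH2–CH2CO2; C6=CMe2 (acetone); C2–CH3 (cuprate); C1–C2 (ring B); then C8a–C1 and C4a–C4 together.
- Enabling feature: with C5 as a ketone, ring A is 2-methylcyclohexanone whose α-carbon is the methyl-bearing C4a and whose β-carbon is C8a. The two ring-B bonds leaving them (C8a–C1, C4a–C4) are trans, which is the pattern of a conjugate addition with enolate capture on 2-methylcyclohex-2-enone.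
- Forward: aryl fragment (steps 1–4); three-component coupling on ring A, no ring formed (step 5); ring B closed 6-endo by a radical (step 8); C2 methyl and C4 deoxygenation (steps 9–12); C5/C6 elaboration (steps 13–17); quinone (step 18).
- Stereochemistry: C8a from the chiral copper–phosphoramidite catalyst; C4a from aldol capture anti to the C8a arm; C1 from a chair transition state (methyl axial); C2 from axial cuprate attack; C5 from hydroboration anti to the C4a methyl.

Key step: step 5

Remark: the carbinol carbon of 12–13 and C6 of 25–26 later become sp2 and are written as the expected isomers. L is the (S)-binaphthol-derived N,N-bis[(R)-1-phenylethyl]phosphoramidite; the sense of induction is not predicted here, so its mirror image is taken if needed to give (3R)-12.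

**Route**

Step 1
Reactants: 1 2-bromo-6-methylphenol
Product: 2 2-bromo-6-methyl-1,4-benzoquinone
Conditions: K2[ON(SO3)2] (2.2 equiv), KH2PO4, H2O/acetone, 0 °C → rt
Reagents that add atoms: potassium nitrosodisulfonate, [K+].[K+].[O]N(S(=O)(=O)[O-])S(=O)(=O)[O-]
Why: Teuber oxidation: the phenoxyl radical is trapped by a second nitroxide at the free para carbon and the adduct collapses to the para-quinone.

Step 2
Reactants: 2 2-bromo-6-methyl-1,4-benzoquinone
Product: 4 1-bromo-2,5-dimethoxy-3-methylbenzene, via hydroquinone 3 (not isolated)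
Conditions: Na2S2O4, EtOAc/H2O, rt; then MeI, K2CO3, acetone, 56 °C, argon
Reagents that add atoms: iodomethane, CI
Why: Dithionite reduction followed by Williamson methylation of both phenols; telescoping under argon keeps the hydroquinone from re-oxidising.

Step 3
Reactants: 4 1-bromo-2,5-dimethoxy-3-methylbenzene; 5 2,3-dibromoprop-1-ene
Product: 7 1-(2-bromoprop-2-en-1-yl)-2,5-dimethoxy-3-methylbenzene, via arylmagnesium bromide 6 (not isolated)
Conditions: Mg, THF, 50 °C; then 5, CuBr·SMe2 (5 mol %), THF, 0 °C → rt
Reagents that add atoms: none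
Why: Grignard formation and copper-catalysed substitution at the allylic bromide of 5 (Grignard allylation); the alkenyl bromide is much less reactive and stays.

Step 4
Reactants: 7 1-(2-bromoprop-2-en-1-yl)-2,5-dimethoxy-3-methylbenzene
Product: 8 [3-(2,5-dimethoxy-3-methylphenyl)prop-1-en-2-yl]magnesium bromide
Conditions: Mg turnings, THF, 45 °C; titrated solution used directly
Reagents that add atoms: magnesium, [Mg]
Why: Direct magnesium insertion into the alkenyl C–Br bond (Grignard formation); there is no leaving group β to the metal, so the reagent should be stable in solution.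

Step 5
Reactants: 8 [3-(2,5-dimethoxy-3-methylphenyl)prop-1-en-2-yl]magnesium bromide; 9 2-methylcyclohex-2-en-1-one; 10 acrolein
Product: 12 (2S,3R)-3-[3-(2,5-dimethoxy-3-methylphenyl)prop-1-en-2-yl]-2-[(1S)-1-hydroxyprop-2-en-1-yl]-2-methylcyclohexan-1-one, via magnesium enolate 11 (not isolated)
Conditions: CuBr·SMe2 (5 mol %), L (10 mol %), t-BuOMe/THF, −78 °C, slow addition of 8 to 9; then 10, −78 °C; aq. NH4Cl at −78 °C
Reagents that add atoms: none
Why: Transmetalation of 8 to ligand-bound copper gives an alkenylcuprate that adds to the β-carbon of 9 (π-complex, oxidative addition, reductive elimination), forming C8a–C1 and releasing the regiodefined magnesium enolate 11, whose tetrasubstituted carbon then adds to the carbonyl of 10 through a closed six-membered transition state, forming C4a–C4. The closest known reaction type is the copper-catalysed asymmetric conjugate addition of Grignard reagents to 2-substituted cyclic enones with electrophilic capture of the enolate (tandem conjugate addition–aldol), alkenyl donors being its less explored members. No ring closes. C8a is set by the chiral phosphoramidite–copper complex through enone face selection; C4a is set by the new C8a arm, the aldehyde approaching anti to it so that the two future ring-B bonds are trans and the methyl is cis to the arm; the carbinol centre follows from the chair transition state and is erased in step 7. The step needs 1,4- over 1,2-addition of 8 (copper catalysis, slow addition, −78 °C), 1,2- over 1,4-attack on acrolein (hard magnesium enolate, −78 °C) and survival of the aldol (cold quench); the α-methyl enone and the quaternary, non-dehydratable aldol centre support all three.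

Step 6
Reactants: 12 aldol adduct
Product: 13 (1S)-1-{(6S,7R)-7-[3-(2,5-dimethoxy-3-methylphenyl)prop-1-en-2-yl]-6-methyl-1,4-dioxaspiro[4.5]decan-6-yl}prop-2-en-1-ol
Conditions: HOCH2CH2OH (excess), TsOH·H2O (10 mol %), 4 Å MS, CH2Cl2, rt
Reagents that add atoms: ethylene glycol, OCCO
Why: Acid-catalysed dioxolane formation at room temperature, as known for α-quaternary cyclohexanones of the Wieland–Miescher type; C4a has no hydrogen, so the aldol cannot dehydrate, and the mild conditions should spare the carbinol and the 1,1-disubstituted alkene.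

Step 7
Reactants: 13 hydroxy ketal
Product: 14 1-{(6S,7R)-7-[3-(2,5-dimethoxy-3-methylphenyl)prop-1-en-2-yl]-6-methyl-1,4-dioxaspiro[4.5]decan-6-yl}prop-2-en-1-one
Conditions: Dess–Martin periodinane, pyridine, CH2Cl2, 0 °C → rt
Reagents that add atoms: none
Why: Dess–Martin oxidation of the secondary allylic alcohol under pyridine buffering gives the vinyl ketone without touching the ketal; both carbinol epimers converge.

Step 8
Reactants: 14 vinyl ketone
Product: 15 trans-fused 1-(ArCH2)-1,4a-dimethyl-5,5-(ethylenedioxy)decalin-4-one (C1 methyl cis to C4a methyl; C8a–H trans to both)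
Conditions: Fe(acac)3 (30 mol %), PhSiH3, EtOH/HOCH2CH2OH (5:1), 0.01 M, 60 °C
Reagents that add atoms: none
Why: Metal-hydride hydrogen-atom transfer (iron/silane, Mukaiyama type) to the CH2 terminus of the 1,1-disubstituted alkene gives the tertiary C1 radical, which adds 6-endo to the β-carbon of the vinyl ketone (intramolecular Giese reaction) before the α-keto radical is reduced and protonated; the trans fusion is preset by C8a and C4a, and C1 is set in a chair transition state with the smaller methyl axial and the arylmethyl group equatorial.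

Step 9
Reactants: 15 decalin-4-one ketal
Product: 18 C2=C3 enone of 15 (1-(ArCH2)-1,4a-dimethyl-5,5-(ethylenedioxy)-Δ2-octalin-4-one), via lithium enolate 16 (not isolated), via silyl enol ether 17 (not isolated)
Conditions: LiN(iPr)2, THF, −78 °C; Me3SiCl; then Pd(OAc)2 (1.1 equiv), MeCN, rt
Reagents that add atoms: none
Why: Saegusa–Ito oxidation: C3 is the only enolisable position of the C4 ketone, so the silyl enol ether is regiodefined and palladium acetate delivers the enone by β-hydride elimination.

Step 10
Reactants: 18 enone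
Product: 20 C4 enol triflate (C3=C4) carrying the axial C2 methyl (trans to the C1 methyl), via lithium enolate 19 (not isolated)
Conditions: Me2CuLi (from CuBr·SMe2 + 2 MeLi), Et2O, −78 → −20 °C; then PhNTf2, THF/DMPU, −20 °C → rt
Reagents that add atoms: lithium dimethylcuprate, [Li+].C[Cu-]C; N-phenylbis(trifluoromethanesulfonimide), O=S(=O)(N(c1ccccc1)S(=O)(=O)C(F)(F)F)C(F)(F)F
Why: Gilman cuprate conjugate addition occurs axially at C2 from the face opposite the axial methyl groups on C1 and C4a, setting the axial C2 methyl, and the enolate is O-sulfonylated to the enol triflate.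

Step 11
Reactants: 20 enol triflate
Product: 21 Δ3-alkene (1-(ArCH2)-1,2,4a-trimethyl-5,5-(ethylenedioxy)-Δ3-octalin)
Conditions: Pd(OAc)2 (5 mol %), PPh3 (10 mol %), HCO2H, Bu3N, DMF, 60 °C
Reagents that add atoms: none
Why: Palladium-catalysed formate reduction of the enol triflate (oxidative addition, decarboxylation of formate, reductive elimination) replaces C–O by C–H and so removes the C4 oxygen.

Step 12
Reactants: 21 Δ3-alkene
Product: 23 1-(ArCH2)-1,2,4a-trimethyldecalin-5-one, via saturated ketal 22 (not isolated)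
Conditions: H2 (3 atm), Pd/C, EtOAc, rt; filter; then 2 M HCl, THF, 40 °C
Reagents that add atoms: water, O
Why: Catalytic hydrogenation saturates the cis-disubstituted C3=C4 alkene without creating a stereocentre, and acid hydrolysis of the dioxolane then frees the C5 ketone.

Step 13
Reactants: 23 decalin-5-one
Product: 25 6-(2-hydroxypropan-2-yl)decalin-5-one (substituent equatorial), via lithium enolate 24 (not isolated)
Conditions: LiN(iPr)2, THF, −78 °C; ZnCl2; acetone, −78 → −40 °C; AcOH
Reagents that add atoms: acetone, CC(C)=O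
Why: Enolisation is possible only towards C6 because C4a is quaternary, and the zinc-tempered enolate adds to acetone in a directed aldol reaction; the C6 centre is erased in step 14.

Step 14
Reactants: 25 β-hydroxy ketone
Product: 27 6-(propan-2-ylidene)decalin-5-one, via tertiary mesylate 26 (not isolated)
Conditions: MsCl, Et3N, CH2Cl2, 0 °C; then DBU, rt
Reagents that add atoms: none
Why: Mesylation of the tertiary alcohol and DBU-induced E1cB elimination through the ketone enolate give the conjugated tetrasubstituted alkene; any isopropenyl isomer should be drawn into conjugation by the base.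

Step 15
Reactants: 27 isopropylidene ketone
Product: 28 5-methylidene-6-(propan-2-ylidene)decalin
Conditions: Cp2TiMe2, toluene, 75 °C, dark
Reagents that add atoms: dimethyltitanocene, C[Ti+2]C.[cH-]1cccc1.[cH-]1cccc1
Why: Petasis methylenation: the titanium methylidene formed on heating undergoes [2+2] cycloaddition and cycloreversion with the hindered carbonyl and, being non-basic, does not deconjugate the enone through its γ-hydrogens.

Step 16
Reactants: 28 diene
Product: 30 ethyl 3-[decalin-5-yl]propanoate (arm equatorial and cis to the C4a methyl), via alkylborane 29 (not isolated)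
Conditions: 9-BBN, THF, 65 °C; then BrCH2CO2Et, KOtBu, t-BuOH/THF, 0 °C → rt
Reagents that add atoms: ethyl bromoacetate, CCOC(=O)CBr
Why: 9-BBN hydroborates only the 1,1-disubstituted alkene, boron going to CH2 and hydrogen to C5 from the face opposite the axial C4a methyl, and the B-alkyl group then migrates to the carbanion carbon of the bromoacetate enolate with loss of bromide (Brown α-halo ester alkylation), which completes the three-carbon arm.

Step 17
Reactants: 30 ethyl ester
Product: 31 3-[decalin-5-yl]propanoic acid (hydroquinone dimethyl ether of the target)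
Conditions: LiOH, THF/MeOH/H2O, rt; then 1 M HCl
Reagents that add atoms: lithium hydroxide, [Li+].[OH-]
Why: Saponification is done before the base-sensitive quinone is unveiled.

Step 18
Reactants: 31 acid
Product: 32 target quinone CNP0271365.1
Conditions: (NH4)2Ce(NO3)6 (2.5 equiv), MeCN/H2O, 0 °C
Reagents that add atoms: water, O
Why: Oxidative demethylation of the para-dimethoxyarene (arene radical cation, addition of water, loss of methanol) gives the para-quinone; the electron-rich arene should be oxidised before the tetrasubstituted alkene at 0 °C.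

**Compound list**

1 | 2-bromo-6-methylphenol | Cc1cccc(Br)c1O | starting material
2 | 2-bromo-6-methyl-1,4-benzoquinone | CC1=CC(=O)C=C(Br)C1=O | intermediate
3 | 2-bromo-6-methylbenzene-1,4-diol | Cc1cc(O)cc(Br)c1O | intermediate
4 | 1-bromo-2,5-dimethoxy-3-methylbenzene | COc1cc(C)c(OC)c(Br)c1 | intermediate
5 | 2,3-dibromoprop-1-ene | C=C(Br)CBr | starting material
6 | (2,5-dimethoxy-3-methylphenyl)magnesium bromide | COc1cc(C)c(OC)c([Mg]Br)c1 | intermediate
7 | 1-(2-bromoprop-2-en-1-yl)-2,5-dimethoxy-3-methylbenzene | C=C(Br)Cc1cc(OC)cc(C)c1OC | intermediate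
8 | [3-(2,5-dimethoxy-3-methylphenyl)prop-1-en-2-yl]magnesium bromide | C=C(Cc1c(OC)c(C)cc(OC)c1)[Mg]Br | intermediate
9 | 2-methylcyclohex-2-en-1-one | CC1=CCCCC1=O | starting material
10 | acrolein | C=CC=O | starting material
11 | bromomagnesium enolate (C1=C2) of (3R)-3-[3-Ar-prop-1-en-2-yl]-2-methylcyclohexanone | COc1cc(C)c(OC)c(CC(=C)[C@H]2CCCC(O[Mg]Br)=C2C)c1 | intermediate
12 | (2S,3R)-3-[3-(2,5-dimethoxy-3-methylphenyl)prop-1-en-2-yl]-2-[(1S)-1-hydroxyprop-2-en-1-yl]-2-methylcyclohexan-1-one | COc1cc(C)c(OC)c(CC(=C)[C@H]3CCCC(=O)[C@]3(C)[C@@H](O)C=C)c1 | intermediate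
13 | (1S)-1-{(6S,7R)-7-[3-Ar-prop-1-en-2-yl]-6-methyl-1,4-dioxaspiro[4.5]decan-6-yl}prop-2-en-1-ol | COc1cc(C)c(OC)c(CC(=C)[C@H]3CCCC4(OCCO4)[C@]3(C)[C@@H](O)C=C)c1 | intermediate
14 | 1-{(6S,7R)-7-[3-Ar-prop-1-en-2-yl]-6-methyl-1,4-dioxaspiro[4.5]decan-6-yl}prop-2-en-1-one | COc1cc(C)c(OC)c(CC(=C)[C@H]3CCCC4(OCCO4)[C@]3(C)C(=O)C=C)c1 | intermediate
15 | trans-fused 1-(ArCH2)-1,4a-dimethyl-5,5-(ethylenedioxy)decalin-4-one; C1 methyl axial and cis to C4a methyl, ArCH2 equatorial | COc1cc(C)c(OC)c(C[C@]2(C)[C@H]3CCCC4(OCCO4)[C@]3(C)C(=O)CC2)c1 | intermediate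
16 | lithium enolate (C3=C4) of 15 | COc1cc(C)c(OC)c(C[C@]2(C)[C@H]3CCCC4(OCCO4)[C@]3(C)C(O[Li])=CC2)c1 | intermediate
17 | trimethylsilyl enol ether (C3=C4) of 15 | COc1cc(C)c(OC)c(C[C@]2(C)[C@H]3CCCC4(OCCO4)[C@]3(C)C(O[Si](C)(C)C)=CC2)c1 | intermediate
18 | C2=C3 enone: 1-(ArCH2)-1,4a-dimethyl-5,5-(ethylenedioxy)-Δ2-octalin-4-one | COc1cc(C)c(OC)c(C[C@]2(C)[C@H]3CCCC4(OCCO4)[C@]3(C)C(=O)C=C2)c1 | intermediate
19 | lithium enolate (C3=C4) with axial C2 methyl | COc1cc(C)c(OC)c(C[C@]2(C)[C@H]3CCCC4(OCCO4)[C@]3(C)C(O[Li])=C[C@@H]2C)c1 | intermediate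
20 | C4 enol triflate (C3=C4); C2 methyl axial, trans to C1 methyl | COc1cc(C)c(OC)c(C[C@]2(C)[C@H]3CCCC4(OCCO4)[C@]3(C)C(OS(=O)(=O)C(F)(F)F)=C[C@@H]2C)c1 | intermediate
21 | 1-(ArCH2)-1,2,4a-trimethyl-5,5-(ethylenedioxy)-Δ3-octalin | COc1cc(C)c(OC)c(C[C@]2(C)[C@H]3CCCC4(OCCO4)[C@]3(C)C=C[C@@H]2C)c1 | intermediate
22 | 1-(ArCH2)-1,2,4a-trimethyl-5,5-(ethylenedioxy)decalin | COc1cc(C)c(OC)c(C[C@]2(C)[C@H]3CCCC4(OCCO4)[C@]3(C)CC[C@@H]2C)c1 | intermediate
23 | 1-(ArCH2)-1,2,4a-trimethyldecalin-5-one | COc1cc(C)c(OC)c(C[C@]2(C)[C@H]3CCCC(=O)[C@]3(C)CC[C@@H]2C)c1 | intermediate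
24 | lithium enolate (C5=C6) of 23 | COc1cc(C)c(OC)c(C[C@]2(C)[C@H]3CCC=C(O[Li])[C@]3(C)CC[C@@H]2C)c1 | intermediate
25 | 6-(2-hydroxypropan-2-yl) derivative of 23, substituent equatorial | COc1cc(C)c(OC)c(C[C@]2(C)[C@H]3CC[C@H](C(C)(C)O)C(=O)[C@]3(C)CC[C@@H]2C)c1 | intermediate
26 | tertiary methanesulfonate of 25 | COc1cc(C)c(OC)c(C[C@]2(C)[C@H]3CC[C@H](C(C)(C)OS(C)(=O)=O)C(=O)[C@]3(C)CC[C@@H]2C)c1 | intermediate
27 | 1-(ArCH2)-1,2,4a-trimethyl-6-(propan-2-ylidene)decalin-5-one | COc1cc(C)c(OC)c(C[C@]2(C)[C@H]3CCC(=C(C)C)C(=O)[C@]3(C)CC[C@@H]2C)c1 | intermediate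
28 | 1-(ArCH2)-1,2,4a-trimethyl-5-methylidene-6-(propan-2-ylidene)decalin | COc1cc(C)c(OC)c(C[C@]2(C)[C@H]3CCC(=C(C)C)C(=C)[C@]3(C)CC[C@@H]2C)c1 | intermediate
29 | 9-[(decalin-5-yl)methyl]-9-borabicyclo[3.3.1]nonane; C5–H trans to C4a methyl | COc1cc(C)c(OC)c(C[C@]2(C)[C@H]3CCC(=C(C)C)[C@@H](CB4C5CCCC4CCC5)[C@]3(C)CC[C@@H]2C)c1 | intermediate
30 | ethyl 3-[1-(ArCH2)-1,2,4a-trimethyl-6-(propan-2-ylidene)decalin-5-yl]propanoate | COc1cc(C)c(OC)c(C[C@]2(C)[C@H]3CCC(=C(C)C)[C@@H](CCC(=O)OCC)[C@]3(C)CC[C@@H]2C)c1 | intermediate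
31 | 3-[1-(ArCH2)-1,2,4a-trimethyl-6-(propan-2-ylidene)decalin-5-yl]propanoic acid | COc1cc(C)c(OC)c(C[C@]2(C)[C@H]3CCC(=C(C)C)[C@@H](CCC(=O)O)[C@]3(C)CC[C@@H]2C)c1 | intermediate
32 | 3-{(1S,2S,4aR,5S,8aR)-1,2,4a-trimethyl-1-[(5-methyl-3,6-dioxocyclohexa-1,4-dien-1-yl)methyl]-6-(propan-2-ylidene)decalin-5-yl}propanoic acid (locants as defined above) | CC1=CC(=O)C=C(C[C@]2(C)[C@H]3CCC(=C(C)C)[C@@H](CCC(=O)O)[C@]3(C)CC[C@@H]2C)C1=O | target

**Step count and risks**

Total: 18 steps. Longest linear sequence: 18 steps (1 → 32; 5, 9 and 10 are bought).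

Steps most likely to fail:

1. Step 5. The magnesium enolate 11 may be captured poorly by acrolein (proton transfer, conjugate addition to the enal, reversal of the aldol on warming), and with both bond formations in one flask neither can be tuned alone. The enantioselectivity of the alkenyl transfer is a second uncertainty. Fallback, setting out from 11: instead of acrolein, Me3SiCl/Et3N/DMPU is added to give the trimethylsilyl enol ether F1, which is isolated so that the conjugate addition can be assayed and optimised separately. MeLi in THF at 0 °C then cleaves it to the lithium enolate F2, and acrolein at −78 °C gives the aldol, returning to the route at 12.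

2. Step 8. Hydrogen transfer to the C1 radical or to the vinyl ketone may outrun ring closure (net reduction), and the iron hydride may degrade the vinyl ketone. Fallback, setting out from 13: cobalt-mediated Markovnikov hydrobromination (Co(acac)2, t-BuOOH, Et3SiH, TsBr, n-PrOH) of the 1,1-disubstituted alkene, the faster hydrogen-atom acceptor, would give the tertiary bromide F3. Dess–Martin oxidation gives the bromo vinyl ketone F4. Bu3SnH/AIBN in dilute benzene at 80 °C (syringe pump) then generates the same C1 radical by bromine abstraction, with no metal hydride present, and closes ring B 6-endo, returning to the route at 15.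

3. Step 15. The carbonyl of 27 is flanked by a quaternary carbon and a tetrasubstituted alkene carbon, so the titanium methylidene may fail to add or may decompose first. Fallback, setting out from 27: Me3SiCH2Li/CeCl3 in THF at −78 °C adds a small, non-basic nucleophile to the carbonyl to give the β-hydroxysilane F5. KH in THF then effects Peterson elimination to the diene, returning to the route at 28.

**Further compounds**

F1 | step 5 | trimethylsilyl enol ether (C1=C2) of (3R)-3-[3-Ar-prop-1-en-2-yl]-2-methylcyclohexanone | COc1cc(C)c(OC)c(CC(=C)[C@H]2CCCC(O[Si](C)(C)C)=C2C)c1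
F2 | step 5 | lithium enolate (C1=C2) of (3R)-3-[3-Ar-prop-1-en-2-yl]-2-methylcyclohexanone | COc1cc(C)c(OC)c(CC(=C)[C@H]2CCCC(O[Li])=C2C)c1
F3 | step 8 | tertiary bromide from Markovnikov HBr addition to the 1,1-disubstituted alkene of 13 (either epimer at the C–Br carbon) | COc1cc(C)c(OC)c(CC(C)(Br)[C@H]3CCCC4(OCCO4)[C@]3(C)[C@@H](O)C=C)c1
F4 | step 8 | bromo vinyl ketone from oxidation of F3 | COc1cc(C)c(OC)c(CC(C)(Br)[C@H]3CCCC4(OCCO4)[C@]3(C)C(=O)C=C)c1
F5 | step 15 | 5-hydroxy-5-[(trimethylsilyl)methyl] adduct of 27 (either C5 epimer) | COc1cc(C)c(OC)c(C[C@]2(C)[C@H]3CCC(=C(C)C)C(O)(C[Si](C)(C)C)[C@]3(C)CC[C@@H]2C)c1
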